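**Retrosynthetic overview**
1. Target 18 ⇐ aryl ketone 17 by Felkin-selective hydride reduction, which sets the carbinol centre last.
2. 17 ⇐ secondary nitro compound 16 by a Nef reaction; the CH2OH of 16 is the reduced aldehyde of the cyclisation product.
3. The oxolane (the only ring formed) ⇐ enal 5 + nitroallyl alcohol 13: amine-catalysed oxa-Michael addition makes O1–C2, then an intramolecular enamine Michael addition onto the tethered nitroalkene closes the ring at C3–C4.
4. 5 ⇐ 3,4,5-trimethoxybenzaldehyde (Wittig, DIBAL-H, MnO2); 13 ⇐ 4-bromoveratrole + nitromethane (Pd arylation), then Henry/elimination with TBSOCH2CHO and desilylation.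

Assumption: ring atoms are labelled O1, C2 (CH–aryl), C3 (CH–CH2OH), C4, C5 and the carbinol carbon C7'. The nitro-bearing carbon of 15/16 is an epimer mixture that is erased in step 8.

**Route**

Step 1
Reactants: 1 3,4,5-trimethoxybenzaldehyde; 2 ethyl (triphenylphosphoranylidene)acetate
Product: 3 ethyl (E)-3-(3,4,5-trimethoxyphenyl)prop-2-enoate
Conditions: toluene, 90 °C
Reagents that add atoms: none
Why: Wittig olefination with a stabilised ylide is reliably E-selective for aryl aldehydes.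

Step 2
Reactants: 3 ethyl (E)-3-(3,4,5-trimethoxyphenyl)prop-2-enoate
Product: 4 (E)-3-(3,4,5-trimethoxyphenyl)prop-2-en-1-ol
Conditions: DIBAL-H (2.3 equiv), CH2Cl2, −78 °C; Rochelle salt work-up
Reagents that add atoms: none
Why: DIBAL-H ester reduction gives clean 1,2-reduction of the enoate to the allylic alcohol without touching the alkene or aryl ethers.

Step 3
Reactants: 4 (E)-3-(3,4,5-trimethoxyphenyl)prop-2-en-1-ol
Product: 5 (E)-3-(3,4,5-trimethoxyphenyl)prop-2-enal
Conditions: activated MnO2 (10 equiv), CH2Cl2, rt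
Reagents that add atoms: none
Why: MnO2 allylic oxidation stops at the enal and keeps the E geometry.

Step 4
Reactants: 6 4-bromo-1,2-dimethoxybenzene; 7 nitromethane
Product: 8 1,2-dimethoxy-4-(nitromethyl)benzene
Conditions: Pd2(dba)3 (2.5 mol %), XPhos (6 mol %), Cs2CO3 (1.2 equiv), MeNO2/1,4-dioxane, 4 Å MS, 50 °C; aq. NH4Cl
Reagents that add atoms: none
Why: Pd-catalysed α-arylation of nitromethane (cross-coupling of the nitronate) works on electron-rich aryl bromides and stops at mono-arylation because the product nitronate is unreactive.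

Step 5
Reactants: 8 1,2-dimethoxy-4-(nitromethyl)benzene; 9 2-[(tert-butyldimethylsilyl)oxy]acetaldehyde
Product: 12 (E)-tert-butyl{[3-(3,4-dimethoxyphenyl)-3-nitroprop-2-en-1-yl]oxy}dimethylsilane, via nitro alcohol 10 (not isolated), via mesylate 11 (not isolated)
Conditions: DBU (10 mol %), THF, 0 °C; then MsCl, Et3N, CH2Cl2, −20 → 0 °C
Reagents that add atoms: none
Why: Henry (nitroaldol) addition of the acidic benzylic nitronate, then mesylation and E1cB elimination, gives the conjugated nitroalkene, mainly E; its geometry and the two transient stereocentres are not carried into the target.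

Step 6
Reactants: 12 (E)-tert-butyl{[3-(3,4-dimethoxyphenyl)-3-nitroprop-2-en-1-yl]oxy}dimethylsilane
Product: 13 (E)-3-(3,4-dimethoxyphenyl)-3-nitroprop-2-en-1-ol
Conditions: 48% aq. HF, MeCN, 0 °C → rt
Reagents that add atoms: none
Why: Acidic HF desilylation frees the primary alcohol without the basic fluoride conditions that would cause oxa-Michael addition or deconjugation of the nitroalkene.

Step 7
Reactants: 5 (E)-3-(3,4,5-trimethoxyphenyl)prop-2-enal (1.3 equiv); 13 (E)-3-(3,4-dimethoxyphenyl)-3-nitroprop-2-en-1-ol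
Product: 16 [(2R,3S,4S)-4-[(3,4-dimethoxyphenyl)(nitro)methyl]-2-(3,4,5-trimethoxyphenyl)oxolan-3-yl]methanol, via oxa-Michael adduct 14 (not isolated), via nitro aldehyde 15 (not isolated)
Conditions: (R)-2-[diphenyl(trimethylsilyloxy)methyl]pyrrolidine (20 mol %), PhCO2H (20 mol %), toluene, rt; then MeOH, NaBH4, 0 °C
Reagents that add atoms: none
Why: Iminium–enamine domino oxa-Michael/intramolecular Michael reaction: the (R)-catalyst shields one face of the E-iminium so the alcohol adds reversibly to give C2 (R); the derived E-enamine then attacks the tethered nitroalkene through its open face in a ring-closing 5-exo-trig Michael addition that places CHO trans to the aryl (C3) and the nitrobenzyl arm trans to CHO (C4, synclinal enamine/nitroalkene transition state, all-trans ring); in-situ NaBH4 reduction then fixes the epimerisable C3 as CH2OH.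

Step 8
Reactants: 16 [(2R,3S,4S)-4-[(3,4-dimethoxyphenyl)(nitro)methyl]-2-(3,4,5-trimethoxyphenyl)oxolan-3-yl]methanol
Product: 17 (3,4-dimethoxyphenyl)[(3R,4S,5R)-4-(hydroxymethyl)-5-(3,4,5-trimethoxyphenyl)oxolan-3-yl]methanone
Conditions: NaOH (1.1 equiv), MeOH, 0 °C; then Oxone, aq. Na2HPO4 buffer, 0 °C → rt
Reagents that add atoms: Oxone (active component potassium peroxymonosulfate) [K+].[O-]S(=O)(=O)OO
Why: Oxidative Nef reaction: the benzylic nitronate is hydroxylated at carbon by peroxymonosulfate and loses nitrite to give the aryl ketone, both nitro epimers converging, while the near-neutral buffer avoids epimerisation at C4.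

Step 9
Reactants: 17 (3,4-dimethoxyphenyl)[(3R,4S,5R)-4-(hydroxymethyl)-5-(3,4,5-trimethoxyphenyl)oxolan-3-yl]methanone
Product: 18 (S)-(3,4-dimethoxyphenyl)[(3R,4S,5R)-4-(hydroxymethyl)-5-(3,4,5-trimethoxyphenyl)oxolan-3-yl]methanol
Conditions: L-Selectride (2.5 equiv), THF, −78 °C; then H2O
Reagents that add atoms: none
Why: Felkin–Anh-controlled ketone reduction: the bulky hydride attacks anti to the branched ring carbon C3 with the α-H turned toward the aryl group, which converts the (R)-α-centre into the (S)-carbinol (a chelate through the ring oxygen predicts the same face).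

**Compound list**
1 | 3,4,5-trimethoxybenzaldehyde | COc1cc(C=O)cc(OC)c1OC | starting material
2 | ethyl (triphenylphosphoranylidene)acetate | CCOC(=O)C=P(c1ccccc1)(c1ccccc1)c1ccccc1 | starting material
3 | ethyl (E)-3-(3,4,5-trimethoxyphenyl)prop-2-enoate | CCOC(=O)/C=C/c1cc(OC)c(OC)c(OC)c1 | intermediate
4 | (E)-3-(3,4,5-trimethoxyphenyl)prop-2-en-1-ol | OC/C=C/c1cc(OC)c(OC)c(OC)c1 | intermediate
5 | (E)-3-(3,4,5-trimethoxyphenyl)prop-2-enal | O=C/C=C/c1cc(OC)c(OC)c(OC)c1 | intermediate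
6 | 4-bromo-1,2-dimethoxybenzene | COc1ccc(Br)cc1OC | starting material
7 | nitromethane | C[N+](=O)[O-] | starting material
8 | 1,2-dimethoxy-4-(nitromethyl)benzene | COc1ccc(C[N+](=O)[O-])cc1OC | intermediate
9 | 2-[(tert-butyldimethylsilyl)oxy]acetaldehyde | CC(C)(C)[Si](C)(C)OCC=O | starting material
10 | 3-[(tert-butyldimethylsilyl)oxy]-1-(3,4-dimethoxyphenyl)-1-nitropropan-2-ol (diastereomer mixture) | CC(C)(C)[Si](C)(C)OCC(O)C(c1ccc(OC)c(OC)c1)[N+](=O)[O-] | intermediate
11 | 3-[(tert-butyldimethylsilyl)oxy]-1-(3,4-dimethoxyphenyl)-1-nitropropan-2-yl methanesulfonate (diastereomer mixture) | CC(C)(C)[Si](C)(C)OCC(OS(C)(=O)=O)C(c1ccc(OC)c(OC)c1)[N+](=O)[O-] | intermediate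
12 | (E)-tert-butyl{[3-(3,4-dimethoxyphenyl)-3-nitroprop-2-en-1-yl]oxy}dimethylsilane | CC(C)(C)[Si](C)(C)OC/C=C(\c1ccc(OC)c(OC)c1)[N+](=O)[O-] | intermediate
13 | (E)-3-(3,4-dimethoxyphenyl)-3-nitroprop-2-en-1-ol | OC/C=C(\c1ccc(OC)c(OC)c1)[N+](=O)[O-] | intermediate
14 | (3R)-3-{[(2E)-3-(3,4-dimethoxyphenyl)-3-nitroprop-2-en-1-yl]oxy}-3-(3,4,5-trimethoxyphenyl)propanal (reacts on as its enamine with the catalyst) | O=CC[C@@H](OC/C=C(\c1ccc(OC)c(OC)c1)[N+](=O)[O-])c1cc(OC)c(OC)c(OC)c1 | intermediate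
15 | (2R,3R,4S)-4-[(3,4-dimethoxyphenyl)(nitro)methyl]-2-(3,4,5-trimethoxyphenyl)oxolane-3-carbaldehyde (nitro carbon epimers) | COc1ccc(C([N+](=O)[O-])[C@H]2CO[C@@H](c3cc(OC)c(OC)c(OC)c3)[C@@H]2C=O)cc1OC | intermediate
16 | [(2R,3S,4S)-4-[(3,4-dimethoxyphenyl)(nitro)methyl]-2-(3,4,5-trimethoxyphenyl)oxolan-3-yl]methanol (nitro carbon epimers) | COc1ccc(C([N+](=O)[O-])[C@H]2CO[C@@H](c3cc(OC)c(OC)c(OC)c3)[C@@H]2CO)cc1OC | intermediate
17 | (3,4-dimethoxyphenyl)[(3R,4S,5R)-4-(hydroxymethyl)-5-(3,4,5-trimethoxyphenyl)oxolan-3-yl]methanone | COc1ccc(C(=O)[C@H]2CO[C@@H](c3cc(OC)c(OC)c(OC)c3)[C@@H]2CO)cc1OC | intermediate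
18 | (S)-(3,4-dimethoxyphenyl)[(3R,4S,5R)-4-(hydroxymethyl)-5-(3,4,5-trimethoxyphenyl)oxolan-3-yl]methanol | COc1ccc([C@@H](O)[C@H]2CO[C@@H](c3cc(OC)c(OC)c(OC)c3)[C@@H]2CO)cc1OC | target

**Step count**
Total steps: 9. Longest linear sequence: 6 (steps 1–3 then 7–9, or steps 4–6 then 7–9), which is two thirds of the total.

**Steps most likely to fail, with fallbacks**

Step 7 (domino oxa-Michael/Michael). Addition of an aliphatic alcohol to the iminium ion is uphill and the nitroallyl alcohol can isomerise under amine catalysis. The fallback sets out from 1 and fixes C2 before the ring closure. Brown allylation ((+)-Ipc2BOMe, allylMgBr, Et2O, −78 °C; NaOH/H2O2) gives (R)-1-(3,4,5-trimethoxyphenyl)but-3-en-1-ol F1. Williamson etherification (NaH, BrCH2CH(OEt)2, TBAI, DMF, 60 °C) gives the diethyl acetal ether F2, and aq. HCl/THF gives the alkoxyacetaldehyde F3. Henry addition of 8 (cat. DBU) gives the nitro alcohol F4, MsCl/Et3N gives the mesylate F5, and elimination gives the nitroalkene F6. Selective cleavage of the terminal alkene (cat. OsO4, NaIO4, 2,6-lutidine, dioxane/H2O) returns to the route at 14, now as an isolated single enantiomer. It is cyclised by the same enamine Michael addition and reduced in situ to 16 as in step 7.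

Step 8 (oxidative Nef). Oxone may epimerise C4 or give over-oxidation. The fallback sets out from 16 and is reductive: SnCl2·2H2O/PhSH/Et3N in MeCN reduces the nitro group to the ketoxime F7, and buffered aqueous TiCl3 (NH4OAc, THF) cleaves the oxime to the ketone, returning at 17.

Step 9 (diastereoselective reduction). Substrate control may give a poor ratio at C7'. The fallback sets out from 17 and uses reagent control on a protected substrate. TBSCl/imidazole gives the silyl ether ketone F8. Reduction with (R)-Me-CBS (cat.) and BH3·SMe2 in THF at −20 °C gives the (S)-carbinol silyl ether F9. TBAF in THF then returns at 18.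

**Further compounds**
F1 | step 7 | (R)-1-(3,4,5-trimethoxyphenyl)but-3-en-1-ol | C=CC[C@@H](O)c1cc(OC)c(OC)c(OC)c1
F2 | step 7 | 5-[(1R)-1-(2,2-diethoxyethoxy)but-3-en-1-yl]-1,2,3-trimethoxybenzene | C=CC[C@@H](OCC(OCC)OCC)c1cc(OC)c(OC)c(OC)c1
F3 | step 7 | 2-{[(1R)-1-(3,4,5-trimethoxyphenyl)but-3-en-1-yl]oxy}acetaldehyde | C=CC[C@@H](OCC=O)c1cc(OC)c(OC)c(OC)c1
F4 | step 7 | 1-(3,4-dimethoxyphenyl)-1-nitro-3-{[(1R)-1-(3,4,5-trimethoxyphenyl)but-3-en-1-yl]oxy}propan-2-ol | C=CC[C@@H](OCC(O)C(c1ccc(OC)c(OC)c1)[N+](=O)[O-])c1cc(OC)c(OC)c(OC)c1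
F5 | step 7 | 1-(3,4-dimethoxyphenyl)-1-nitro-3-{[(1R)-1-(3,4,5-trimethoxyphenyl)but-3-en-1-yl]oxy}propan-2-yl methanesulfonate | C=CC[C@@H](OCC(OS(C)(=O)=O)C(c1ccc(OC)c(OC)c1)[N+](=O)[O-])c1cc(OC)c(OC)c(OC)c1
F6 | step 7 | 5-[(1R)-1-{[(2E)-3-(3,4-dimethoxyphenyl)-3-nitroprop-2-en-1-yl]oxy}but-3-en-1-yl]-1,2,3-trimethoxybenzene | C=CC[C@@H](OC/C=C(\c1ccc(OC)c(OC)c1)[N+](=O)[O-])c1cc(OC)c(OC)c(OC)c1
F7 | step 8 | (3,4-dimethoxyphenyl)[(3S,4S,5R)-4-(hydroxymethyl)-5-(3,4,5-trimethoxyphenyl)oxolan-3-yl]methanone oxime | COc1ccc(C(=NO)[C@H]2CO[C@@H](c3cc(OC)c(OC)c(OC)c3)[C@@H]2CO)cc1OC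
F8 | step 9 | [(3R,4S,5R)-4-{[(tert-butyldimethylsilyl)oxy]methyl}-5-(3,4,5-trimethoxyphenyl)oxolan-3-yl](3,4-dimethoxyphenyl)methanone | COc1ccc(C(=O)[C@H]2CO[C@@H](c3cc(OC)c(OC)c(OC)c3)[C@@H]2CO[Si](C)(C)C(C)(C)C)cc1OC
F9 | step 9 | (S)-[(3R,4S,5R)-4-{[(tert-butyldimethylsilyl)oxy]methyl}-5-(3,4,5-trimethoxyphenyl)oxolan-3-yl](3,4-dimethoxyphenyl)methanol | COc1ccc([C@@H](O)[C@H]2CO[C@@H](c3cc(OC)c(OC)c(OC)c3)[C@@H]2CO[Si](C)(C)C(C)(C)C)cc1OC
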